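**Plan**

- Numbering (germacrane): the ten-membered ring is C1–C10, with Z-C1=C10 (C14 methyl), AcO-C3, E-C4=C5 (C15 methyl), C8H2 and AcO-C9. The butenolide is O–C6–C7=C11–C12(=O), with C13H2OH on C11.
- Enabling feature: C6 is a carbinol carbon. On one side it carries the E-C4=C5 alkene, whose C15 methyl stands cis to C6; this is the signature of a syn methyl-metalation of a terminal alkyne trapped by an aldehyde. On the other side it carries C7=C11, which holds the C12 carboxyl cis to C6, so lactonisation follows by itself.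
- Retrosynthesis: C5–C6, C4–C15 and O–C12 are cut in one operation, which opens both rings to the acyclic ynal ester 23 plus Me2Zn. The cis formyl-acrylate of 23 is unmasked from a 2-silylfuran. Then C7–C8 (furyllithium + epoxide), C9–C10 (vinyllithium + Weinreb amide), C1=C10 (iodo-Wittig) and C2–C3 (allylboration) are cut.
- Forward: chain C8–C10/C1–C5 (steps 1–6), furan piece C6, C7, C11–C13 from 3-furanmethanol (steps 7–8), union (step 9), furan to formyl ester (steps 10–12), ten-membered ring and butenolide in one flask (step 13), silyl-to-acetate exchange (steps 14–15).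
- Stereochemistry: C3 comes from Brown allylboration, C9 from CBS reduction, and C6 from C3 through the folded nickelacycle. Z-C1=C10 comes from the iodo-ylide, E-C4=C5 from syn addition, and the C7=C11 geometry from the furan ring.

Key step: step 13

Remark: the germacrane numbers given above are also used for the acyclic intermediates.

Step 1
Reactants: 1 3-(trimethylsilyl)prop-2-ynal
Product: 3 (S)-1-(trimethylsilyl)hex-5-en-1-yn-3-ol, via diisopinocampheylborinate 2 (not isolated)
Conditions: (−)-Ipc2BOMe, allylMgBr, Et2O, 0 °C to rt; 1, −78 °C; then pH 7 buffer, H2O2, MeOH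
Reagents that add atoms: allylmagnesium bromide C=CC[Mg]Br
Why: Brown asymmetric allylboration through a closed chair transition state, in which the isopinocampheyl groups of the (+)-α-pinene series direct allyl transfer to the aldehyde face that gives the (S)-carbinol (C3), as is usual for aldehydes whose substituent outranks allyl.

Step 2
Reactants: 3 (S)-1-(trimethylsilyl)hex-5-en-1-yn-3-ol
Product: 4 (S)-3-(tert-butyldimethylsilyloxy)-1-(trimethylsilyl)hex-5-en-1-yne
Conditions: TBSCl, imidazole, DMF, rt
Reagents that add atoms: tert-butyldimethylsilyl chloride CC(C)(C)[Si](C)(C)Cl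
Why: Standard imidazole-promoted silylation, which covers the propargylic C3–OH with a group that zerovalent nickel does not ionise and touches no stereocentre.

Step 3
Reactants: 4 (S)-3-(tert-butyldimethylsilyloxy)-1-(trimethylsilyl)hex-5-en-1-yne
Product: 6 (S)-3-(tert-butyldimethylsilyloxy)-5-(trimethylsilyl)pent-4-ynal, via vicinal diol 5 (not isolated)
Conditions: OsO4 (cat.), NaIO4, 2,6-lutidine, dioxane/H2O, rt
Reagents that add atoms: OsO4 O=[Os](=O)(=O)=O (oxygen carrier); NaIO4 [Na+].[O-]I(=O)(=O)=O (oxygen source)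
Why: Lemieux–Johnson cleavage, in which OsO4 dihydroxylates only the terminal alkene (the silylalkyne is inert), NaIO4 cleaves the diol, and 2,6-lutidine buffers the medium so that the β-silyloxy aldehyde should not eliminate.

Step 4
Reactants: 6 (S)-3-(tert-butyldimethylsilyloxy)-5-(trimethylsilyl)pent-4-ynal
Product: 7 (3S,5Z)-3-(tert-butyldimethylsilyloxy)-6-iodo-1-(trimethylsilyl)hept-5-en-1-yne
Conditions: EtPPh3I, n-BuLi, THF, rt; I2, −78 °C; NaN(SiMe3)2, −20 °C; 6, −78 °C
Reagents that add atoms: ethyltriphenylphosphonium iodide CC[P+](c1ccccc1)(c1ccccc1)c1ccccc1.[I-]; iodine II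
Why: Stork–Zhao-type iodo-olefination, in which the non-stabilised α-iodo ylide reacts under kinetic control and should give the Z-2-iodoalkene (iodine cis to C2), a reaction well known for β-silyloxy aldehydes, and this sets the Z-C1=C10 geometry.

Step 5
Reactants: 7 (3S,5Z)-3-(tert-butyldimethylsilyloxy)-6-iodo-1-(trimethylsilyl)hept-5-en-1-yne
Product: 9 (3Z,6S)-6-(tert-butyldimethylsilyloxy)-1-chloro-3-methyl-8-(trimethylsilyl)oct-3-en-7-yn-2-one, via Z-vinyllithium 8 (not isolated)
Conditions: t-BuLi (2 equiv), Et2O, −78 °C; ClCH2C(O)N(OMe)Me, −78 to −40 °C; AcOH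
Reagents that add atoms: 2-chloro-N-methoxy-N-methylacetamide CON(C)C(=O)CCl
Why: Iodine–lithium exchange keeps the alkene geometry at −78 °C, and the Weinreb ketone synthesis stops at the ketone because the chelated tetrahedral adduct survives until the acidic quench.

Step 6
Reactants: 9 (3Z,6S)-6-(tert-butyldimethylsilyloxy)-1-chloro-3-methyl-8-(trimethylsilyl)oct-3-en-7-yn-2-one
Product: 11 (R)-2-[(2Z,5S)-5-(tert-butyldimethylsilyloxy)hept-2-en-6-yn-2-yl]oxirane, via (2R)-chlorohydrin 10 (not isolated)
Conditions: (R)-2-methyl-CBS-oxazaborolidine (cat.), catecholborane, toluene, −78 °C; then MeOH, K2CO3, rt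
Reagents that add atoms: none
Why: Corey–Bakshi–Shibata reduction in which the trisubstituted alkenyl group is the large and CH2Cl the small substituent, so the (R)-catalyst should give the (R)-chlorohydrin (C9 in the spatial arrangement of the target), after which carbonate closes the epoxide by intramolecular Williamson displacement without touching the C9–O bond and methanolysis removes the alkynyl silane.

Step 7
Reactants: 12 3-furanmethanol
Product: 13 3-[(tert-butyldimethylsilyloxy)methyl]furan
Conditions: TBSCl, imidazole, CH2Cl2, rt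
Reagents that add atoms: tert-butyldimethylsilyl chloride CC(C)(C)[Si](C)(C)Cl
Why: Standard silylation of a primary alcohol, which loads the silicon that step 8 moves onto the ring.

Step 8
Reactants: 13 3-[(tert-butyldimethylsilyloxy)methyl]furan
Product: 15 [2-(tert-butyldimethylsilyl)furan-3-yl]methanol, via 2-lithiofuran 14 (not isolated)
Conditions: n-BuLi, HMPA, THF, −78 to 0 °C; H2O
Reagents that add atoms: none
Why: Ether-directed C2 lithiation followed by a 1,4 O-to-C silyl shift (retro-Brook rearrangement), driven by formation of the lithium alkoxide and known for 3-(silyloxymethyl)furans.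

Step 9
Reactants: 15 [2-(tert-butyldimethylsilyl)furan-3-yl]methanol; 11 (R)-2-[(2Z,5S)-5-(tert-butyldimethylsilyloxy)hept-2-en-6-yn-2-yl]oxirane
Product: 18 (2S,3Z,6S)-6-(tert-butyldimethylsilyloxy)-1-[5-(tert-butyldimethylsilyl)-4-(hydroxymethyl)furan-3-yl]-3-methyloct-3-en-7-yn-2-ol, via furan dianion 16 (not isolated), via lithium acetylide 17 (not isolated)
Conditions: 15, n-BuLi (2.2 equiv), DME, 0 °C; 11, n-BuLi (1 equiv), THF, −78 °C; combine, 0 °C to rt; H2O
Reagents that add atoms: none
Why: Alkoxide-directed lithiation of the 2-silylated 3-furanmethanol at ring position 4, followed by SN2 opening of the monosubstituted epoxide by the hard aryllithium at its free CH2 (C8), which forms C7–C8 and leaves the C9–O bond untouched, while SN2′ attack would have to hit the substituted Z-alkene carbon C1 and direct allylic attack a carbon next to the fully substituted C10.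

Step 10
Reactants: 18 (2S,3Z,6S)-6-(tert-butyldimethylsilyloxy)-1-[5-(tert-butyldimethylsilyl)-4-(hydroxymethyl)furan-3-yl]-3-methyloct-3-en-7-yn-2-ol
Product: 19 C3,C9,C13-tris(tert-butyldimethylsilyl) ether of the 2-silylfuran enyne
Conditions: TBSOTf, 2,6-lutidine, CH2Cl2, 0 °C
Reagents that add atoms: tert-butyldimethylsilyl triflate CC(C)(C)[Si](C)(C)OS(=O)(=O)C(F)(F)F
Why: Silyl triflate silylation covers the primary C13–OH and the hindered secondary C9–OH in one operation and leaves the terminal alkyne alone.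

Step 11
Reactants: 19 C3,C9,C13-tris(tert-butyldimethylsilyl) ether of the 2-silylfuran enyne
Product: 22 γ-hydroxybutenolide (lactol epimers at C6), via furan endoperoxide 20 (not isolated), via silyl formylacrylate 21 (not isolated)
Conditions: O2, visible light, tetraphenylporphyrin (cat.), CH2Cl2, −78 °C; then H2O, rt
Reagents that add atoms: oxygen O=O
Why: [4+2] cycloaddition of singlet oxygen to the furan (far faster at −78 °C than the ene reaction of the trisubstituted alkene), then silyl migration to a peroxide oxygen with O–O cleavage, the known regiospecific path from 2-silylfurans to γ-hydroxybutenolides, so that the silicon-bearing carbon becomes the carboxyl C12 and the CH carbon becomes C6 at the aldehyde level, cis across C7=C11.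

Step 12
Reactants: 22 γ-hydroxybutenolide (lactol epimers at C6)
Product: 23 methyl (2Z,5S,6Z,9S)-5,9-bis(tert-butyldimethylsilyloxy)-2-[(tert-butyldimethylsilyloxy)methyl]-3-formyl-6-methylundeca-2,6-dien-10-ynoate
Conditions: MeI, K2CO3, DMF, 0 °C to rt
Reagents that add atoms: iodomethane CI
Why: O-alkylation of the ring-opened carboxylate tautomer, as known for 2-formylbenzoic acid and related pseudo-acids, should give the normal open-chain ester and free the aldehyde, the tetrasubstituted alkene keeping its geometry.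

Step 13
Reactants: 23 methyl (2Z,5S,6Z,9S)-5,9-bis(tert-butyldimethylsilyloxy)-2-[(tert-butyldimethylsilyloxy)methyl]-3-formyl-6-methylundeca-2,6-dien-10-ynoate
Product: 25 (3S,6R,9S)-3,9,13-tris(tert-butyldimethylsilyloxy)germacra-1(10)Z,4E,7(11)-trien-12,6-olide, via methylzinc alkoxide 24 (not isolated)
Conditions: Ni(cod)2 (20 mol %), Me2Zn (3 equiv), THF, 0 °C, 23 added over 10 h (final 2 mM); aq. NH4Cl
Reagents that add atoms: dimethylzinc C[Zn]C
Why: Proposed new method: zerovalent nickel binds the terminal alkyne and the aldehyde of 23 and couples them oxidatively to a planar five-membered oxanickelacycle (new C5–C6 bond), Me2Zn then hands a methyl group to nickel while zinc takes the oxygen, and reductive elimination places that methyl (C15) on C4 on the same side as C6, so the E-C4=C5 alkene follows from syn addition. The closest known reaction types are the Ni(cod)2/organozinc alkylative cyclisation of ynals to five- and six-membered rings, the three-component coupling of terminal alkynes, aldehydes and Me2Zn, and the nickel-catalysed reductive endo macrocyclisation of terminal ynals; new is only the methylative variant in a ten-membered closure that ends in a lactonisation. The carbocycle closes in the 10-endo-dig mode, which is also the innate regiochemistry because the branched C3 substituent prefers the alkyne carbon next to nickel, and the methylzinc alkoxide 24 then closes the butenolide by 5-exo-trig attack on the C12 ester that C7=C11 holds cis to C6. C6 is controlled by C3: to avoid the ligand sphere of nickel the C3–H bond turns towards nickel and the C3 silyloxy group to the outer face, which fixes the alkyne face that looks into the ring, and since the C6–O bond must lie in the plane of the nickelacycle with C7 on the ring side, H6 points outwards, which corresponds to (6R) for (3S). The step needs 1,2-coupling at the aldehyde in preference to reaction at the enoate, to plain methyl addition and to C–O ionisation, and the substrate secures this because C7=C11 is tetrasubstituted, Me2Zn has no β-hydrogen (no reductive path) and is inert to aldehydes without a catalyst, and silyl ethers in place of acetates keep the propargylic C3–O and allylic C9–O bonds out of oxidative addition. Slow addition at high dilution should keep the ynal concentration low enough for ring closure to outrun alkyne oligomerisation.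

Step 14
Reactants: 25 (3S,6R,9S)-3,9,13-tris(tert-butyldimethylsilyloxy)germacra-1(10)Z,4E,7(11)-trien-12,6-olide
Product: 26 (3S,6R,9S)-3,9,13-trihydroxygermacra-1(10)Z,4E,7(11)-trien-12,6-olide
Conditions: HF·pyridine, pyridine, THF, 0 °C to rt
Reagents that add atoms: none
Why: Fluoride cleavage of the three silyl ethers under pyridine-buffered conditions, which avoids base-induced epimerisation at the acidic C6–H and acid-induced transannular cyclisation of the 1,5-diene.

Step 15
Reactants: 26 (3S,6R,9S)-3,9,13-trihydroxygermacra-1(10)Z,4E,7(11)-trien-12,6-olide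
Product: 29 (3S,6R,9S)-3,9-diacetoxy-13-hydroxygermacra-1(10)Z,4E,7(11)-trien-12,6-olide (target), via 13-O-triethylsilyl triol 27 (not isolated), via 13-O-triethylsilyl diacetate 28 (not isolated)
Conditions: TESCl (1.05 equiv), pyridine, CH2Cl2, −40 °C; Ac2O, DMAP, 0 °C to rt; HF·pyridine, 0 °C
Reagents that add atoms: acetic anhydride CC(=O)OC(C)=O; chlorotriethylsilane CC[Si](Cl)(CC)CC (its silicon stays only in 27 and 28)
Why: Transient protection in one flask, in which the primary C13–OH is silylated much faster than the two secondary allylic alcohols, DMAP-catalysed acetylation then takes C3–OH and C9–OH, and buffered fluoride removes the labile primary triethylsilyl ether without touching the acetates or any stereocentre.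

**Compound list**

1 | 3-(trimethylsilyl)prop-2-ynal | C[Si](C)(C)C#CC=O | starting material
2 | diisopinocampheylborinate of 3 | C[Si](C)(C)C#C[C@H](CC=C)OB([C@@H]1C[C@@H]2C[C@H]([C@H]1C)C2(C)C)[C@@H]1C[C@@H]2C[C@H]([C@H]1C)C2(C)C | intermediate
3 | (S)-1-(trimethylsilyl)hex-5-en-1-yn-3-ol | C[Si](C)(C)C#C[C@@H](O)CC=C | intermediate
4 | (S)-3-(tert-butyldimethylsilyloxy)-1-(trimethylsilyl)hex-5-en-1-yne | C[Si](C)(C)C#C[C@@H](O[Si](C)(C)C(C)(C)C)CC=C | intermediate
5 | vicinal diol from 4 (epimers at the new carbinol) | C[Si](C)(C)C#C[C@@H](O[Si](C)(C)C(C)(C)C)CC(O)CO | intermediate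
6 | (S)-3-(tert-butyldimethylsilyloxy)-5-(trimethylsilyl)pent-4-ynal | C[Si](C)(C)C#C[C@@H](O[Si](C)(C)C(C)(C)C)CC=O | intermediate
7 | (3S,5Z)-3-(tert-butyldimethylsilyloxy)-6-iodo-1-(trimethylsilyl)hept-5-en-1-yne | C/C(I)=C/C[C@H](O[Si](C)(C)C(C)(C)C)C#C[Si](C)(C)C | intermediate
8 | Z-vinyllithium from 7 | [Li]/C(C)=C\C[C@H](O[Si](C)(C)C(C)(C)C)C#C[Si](C)(C)C | intermediate
9 | (3Z,6S)-6-(tert-butyldimethylsilyloxy)-1-chloro-3-methyl-8-(trimethylsilyl)oct-3-en-7-yn-2-one | ClCC(=O)/C(C)=C\C[C@H](O[Si](C)(C)C(C)(C)C)C#C[Si](C)(C)C | intermediate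
10 | (2R,3Z,6S)-6-(tert-butyldimethylsilyloxy)-1-chloro-3-methyl-8-(trimethylsilyl)oct-3-en-7-yn-2-ol | ClC[C@H](O)/C(C)=C\C[C@H](O[Si](C)(C)C(C)(C)C)C#C[Si](C)(C)C | intermediate
11 | (R)-2-[(2Z,5S)-5-(tert-butyldimethylsilyloxy)hept-2-en-6-yn-2-yl]oxirane | C1O[C@@H]1/C(C)=C\C[C@H](O[Si](C)(C)C(C)(C)C)C#C | intermediate
12 | 3-furanmethanol | OCc1ccoc1 | starting material
13 | 3-[(tert-butyldimethylsilyloxy)methyl]furan | CC(C)(C)[Si](C)(C)OCc1ccoc1 | intermediate
14 | 2-lithio-3-[(tert-butyldimethylsilyloxy)methyl]furan | [Li]c1occc1CO[Si](C)(C)C(C)(C)C | intermediate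
15 | [2-(tert-butyldimethylsilyl)furan-3-yl]methanol | OCc1ccoc1[Si](C)(C)C(C)(C)C | intermediate
16 | C4,O-dilithio derivative of 15 | [Li]OCc1c([Li])coc1[Si](C)(C)C(C)(C)C | intermediate
17 | lithium acetylide of 11 | C1O[C@@H]1/C(C)=C\C[C@H](O[Si](C)(C)C(C)(C)C)C#C[Li] | intermediate
18 | (2S,3Z,6S)-6-(tert-butyldimethylsilyloxy)-1-[5-(tert-butyldimethylsilyl)-4-(hydroxymethyl)furan-3-yl]-3-methyloct-3-en-7-yn-2-ol | OCc1c(C[C@H](O)/C(C)=C\C[C@H](O[Si](C)(C)C(C)(C)C)C#C)coc1[Si](C)(C)C(C)(C)C | intermediate
19 | C3,C9,C13-tris(tert-butyldimethylsilyl) ether of the 2-silylfuran enyne | CC(C)(C)[Si](C)(C)OCc1c(C[C@H](O[Si](C)(C)C(C)(C)C)/C(C)=C\C[C@H](O[Si](C)(C)C(C)(C)C)C#C)coc1[Si](C)(C)C(C)(C)C | intermediate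
20 | furan endoperoxide of 19 | CC(C)(C)[Si](C)(C)OCC1=C(C[C@H](O[Si](C)(C)C(C)(C)C)/C(C)=C\C[C@H](O[Si](C)(C)C(C)(C)C)C#C)C2OOC1([Si](C)(C)C(C)(C)C)O2 | intermediate
21 | tert-butyldimethylsilyl (Z)-formylacrylate ester | CC(C)(C)[Si](C)(C)OC(=O)/C(CO[Si](C)(C)C(C)(C)C)=C(\C=O)C[C@H](O[Si](C)(C)C(C)(C)C)/C(C)=C\C[C@H](O[Si](C)(C)C(C)(C)C)C#C | intermediate
22 | γ-hydroxybutenolide (lactol epimers at C6) | CC(C)(C)[Si](C)(C)OCC1=C(C[C@H](O[Si](C)(C)C(C)(C)C)/C(C)=C\C[C@H](O[Si](C)(C)C(C)(C)C)C#C)C(O)OC1=O | intermediate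
23 | methyl (2Z,5S,6Z,9S)-5,9-bis(tert-butyldimethylsilyloxy)-2-[(tert-butyldimethylsilyloxy)methyl]-3-formyl-6-methylundeca-2,6-dien-10-ynoate | COC(=O)/C(CO[Si](C)(C)C(C)(C)C)=C(\C=O)C[C@H](O[Si](C)(C)C(C)(C)C)/C(C)=C\C[C@H](O[Si](C)(C)C(C)(C)C)C#C | intermediate
24 | methylzinc alkoxide of the ring-closed C6 hydroxy ester | CC(C)(C)[Si](C)(C)O[C@H]1C/C(=C(\CO[Si](C)(C)C(C)(C)C)C(=O)OC)[C@H](O[Zn]C)/C=C(\C)[C@@H](O[Si](C)(C)C(C)(C)C)C/C=C\1C | intermediate
25 | (3S,6R,9S)-3,9,13-tris(tert-butyldimethylsilyloxy)germacra-1(10)Z,4E,7(11)-trien-12,6-olide | CC(C)(C)[Si](C)(C)O[C@H]1CC2=C(CO[Si](C)(C)C(C)(C)C)C(=O)O[C@@H]2/C=C(\C)[C@@H](O[Si](C)(C)C(C)(C)C)C/C=C\1C | intermediate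
26 | (3S,6R,9S)-3,9,13-trihydroxygermacra-1(10)Z,4E,7(11)-trien-12,6-olide | O[C@H]1CC2=C(CO)C(=O)O[C@@H]2/C=C(\C)[C@@H](O)C/C=C\1C | intermediate
27 | 13-O-triethylsilyl ether of 26 | O[C@H]1CC2=C(CO[Si](CC)(CC)CC)C(=O)O[C@@H]2/C=C(\C)[C@@H](O)C/C=C\1C | intermediate
28 | 13-O-triethylsilyl 3,9-diacetate | CC(=O)O[C@H]1CC2=C(CO[Si](CC)(CC)CC)C(=O)O[C@@H]2/C=C(\C)[C@@H](OC(C)=O)C/C=C\1C | intermediate
29 | (3S,6R,9S)-3,9-diacetoxy-13-hydroxygermacra-1(10)Z,4E,7(11)-trien-12,6-olide | CC(=O)O[C@H]1CC2=C(CO)C(=O)O[C@@H]2/C=C(\C)[C@@H](OC(C)=O)C/C=C\1C | target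

**Step count**

Total step count: 15. Longest linear sequence: 13 (steps 1–6 and 9–15).

**Steps most likely to fail**

1. Step 13.
   - Risk: the slow ten-membered closure may be outrun by oligomerisation of the terminal alkyne on zerovalent nickel or by intermolecular coupling. Methyl transfer to the aldehyde may compete. The folding that is meant to relay C3 to C6 may give poor facial selectivity.
   - Fallback (known chemistry): it sets out from 19 and comes back at 25. Zirconium-catalysed methylalumination of the alkyne of 19 (Me3Al, Cp2ZrCl2, CH2Cl2; Negishi carboalumination) and iodinolysis with I2 would give the E-vinyl iodide F1. Singlet-oxygen cleavage of the silylfuran as in step 11 would give the iodo hydroxybutenolide F2. MeI/K2CO3 as in step 12 would give the iodo formyl ester F3. A Nozaki–Hiyama–Kishi macrocyclisation (CrCl2, NiCl2 cat., DMSO, high dilution) would then form the same C5–C6 bond, and the chromium alkoxide would lactonise to 25.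

2. Step 9.
   - Risk: the aryllithium may attack the vinyl epoxide at the allylic carbon or in the SN2′ mode, or it may be lost by proton transfer before the slow uncatalysed opening takes place.
   - Fallback: it sets out from 15 and 7 and comes back at 19. The dianion 16 made from 15 would be alkylated with allyl bromide to the 4-allylfuran F4. This would be silylated (TBSCl, imidazole) to the allylfuran silyl ether F5 and cleaved (OsO4 cat., NaIO4, 2,6-lutidine) to the furylacetaldehyde F6. Nozaki–Hiyama–Kishi coupling of F6 and 7 (CrCl2, NiCl2 cat., DMSO) would give the allylic alcohol F7 as C9 epimers. Dess–Martin oxidation would give the Z-enone F8. Reduction with (R)-2-methyl-CBS-oxazaborolidine and catecholborane would give the (9S)-alcohol F9, and TBSOTf/2,6-lutidine the silylalkyne tris-silyl ether F10. K2CO3 in MeOH would then free the alkyne to give 19.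

3. Step 4.
   - Risk: the basic ylide may trigger β-elimination of the C3 silyloxy group. Incomplete iodination of the ylide may lead to iodine-free alkene. The Z selectivity may erode.
   - Fallback: it sets out from 6 and comes back at 9. Corey–Fuchs-type dibromoolefination (CBr4, PPh3, CH2Cl2, 0 °C) would give the 1,1-dibromoalkene F11. A palladium-catalysed trans-selective Negishi monomethylation (Me2Zn, PdCl2(DPEphos), THF) would replace only the bromine trans to the chain and give the Z-2-bromoalkene F12. Bromine–lithium exchange (t-BuLi, −78 °C) would lead to the same vinyllithium 8, which is acylated as in step 5 to 9.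

**Further compounds**

F1 | step 13 | E-vinyl iodide from 19 (C5 iodide, C15 methyl in place) | CC(C)(C)[Si](C)(C)OCc1c(C[C@H](O[Si](C)(C)C(C)(C)C)/C(C)=C\C[C@H](O[Si](C)(C)C(C)(C)C)/C(C)=C/I)coc1[Si](C)(C)C(C)(C)C
F2 | step 13 | iodo hydroxybutenolide (lactol epimers) | CC(C)(C)[Si](C)(C)OCC1=C(C[C@H](O[Si](C)(C)C(C)(C)C)/C(C)=C\C[C@H](O[Si](C)(C)C(C)(C)C)/C(C)=C/I)C(O)OC1=O
F3 | step 13 | iodo formyl ester | COC(=O)/C(CO[Si](C)(C)C(C)(C)C)=C(\C=O)C[C@H](O[Si](C)(C)C(C)(C)C)/C(C)=C\C[C@H](O[Si](C)(C)C(C)(C)C)/C(C)=C/I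
F4 | step 9 | [4-allyl-2-(tert-butyldimethylsilyl)furan-3-yl]methanol | OCc1c(CC=C)coc1[Si](C)(C)C(C)(C)C
F5 | step 9 | tert-butyldimethylsilyl ether of F4 | CC(C)(C)[Si](C)(C)OCc1c(CC=C)coc1[Si](C)(C)C(C)(C)C
F6 | step 9 | 2-[5-(tert-butyldimethylsilyl)-4-(tert-butyldimethylsilyloxymethyl)furan-3-yl]acetaldehyde | CC(C)(C)[Si](C)(C)OCc1c(CC=O)coc1[Si](C)(C)C(C)(C)C
F7 | step 9 | allylic alcohol, C9 epimers | CC(C)(C)[Si](C)(C)OCc1c(CC(O)/C(C)=C\C[C@H](O[Si](C)(C)C(C)(C)C)C#C[Si](C)(C)C)coc1[Si](C)(C)C(C)(C)C
F8 | step 9 | Z-enone | CC(C)(C)[Si](C)(C)OCc1c(CC(=O)/C(C)=C\C[C@H](O[Si](C)(C)C(C)(C)C)C#C[Si](C)(C)C)coc1[Si](C)(C)C(C)(C)C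
F9 | step 9 | (9S)-allylic alcohol | CC(C)(C)[Si](C)(C)OCc1c(C[C@H](O)/C(C)=C\C[C@H](O[Si](C)(C)C(C)(C)C)C#C[Si](C)(C)C)coc1[Si](C)(C)C(C)(C)C
F10 | step 9 | C-trimethylsilyl alkyne analogue of 19 | CC(C)(C)[Si](C)(C)OCc1c(C[C@H](O[Si](C)(C)C(C)(C)C)/C(C)=C\C[C@H](O[Si](C)(C)C(C)(C)C)C#C[Si](C)(C)C)coc1[Si](C)(C)C(C)(C)C
F11 | step 4 | (S)-6,6-dibromo-3-(tert-butyldimethylsilyloxy)-1-(trimethylsilyl)hex-5-en-1-yne | BrC(Br)=CC[C@H](O[Si](C)(C)C(C)(C)C)C#C[Si](C)(C)C
F12 | step 4 | (3S,5Z)-6-bromo-3-(tert-butyldimethylsilyloxy)-1-(trimethylsilyl)hept-5-en-1-yne | C/C(Br)=C/C[C@H](O[Si](C)(C)C(C)(C)C)C#C[Si](C)(C)C
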